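## Retrosynthetic overview

1. Target 34 ⇐ global deprotection and kinetic protonation at C11 of macrobicycle 31; ring A (ten-membered lactone) ⇐ Shiina lactonisation (O–C9) of seco acid 30.
2. Ring B (γ-lactone, O–C10) ⇐ C7–OH plus C10 acid, after opening of a temporary butenolide-derived lactone; C4 ketone ⇐ Weinreb amide 24 plus alkylmagnesium bromide 25 (C3–C4).
3. Key bond C6–C11 ⇐ intermolecular Michael addition of the lithium enolate of furylacetate 12 to (S)-butenolide 20, anti to the C7 side chain (sets C6 from C7).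
4. 20 ⇐ tert-butyl acetate/acrolein aldol, Sharpless kinetic resolution, acryloylation, RCM; 12 ⇐ furan + bromide 4, bromination, Reformatsky arylation; 4 and 5 ⇐ (R)-butane-1,3-diol (C1 and C3′ from the chiral pool).
5. Ring order: furan (bought) → temporary butenolide → ring B → ring A.

Convention and assumption: skeleton atoms carry the target locants throughout. C1 = CH(CH3)–O of ring A, C4 = ketone, C6/C7 = ring-fusion carbons (C7 bears O), C9 = ring A C=O, C10 = ring B C=O, C11 = furyl-bearing CH, C3′ = side-chain carbinol. Compounds 22–31 are carried as both C11 epimers (no descriptor at C11 in their SMILES); step 20 converges them.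

## Route

Step 1
Reactants: 1 (R)-butane-1,3-diol
Product: 2 (R)-3-hydroxybutyl 4-methylbenzenesulfonate
Conditions: TsCl (1.05 equiv), Et3N, CH2Cl2, −20 to 0 °C
Reagents that add atoms: 4-toluenesulfonyl chloride, Cc1ccc(cc1)S(Cl)(=O)=O
Why: Selective O-sulfonylation of the less hindered primary hydroxyl, leaving the secondary carbinol stereocentre untouched.

Step 2
Reactants: 2 (R)-3-hydroxybutyl 4-methylbenzenesulfonate
Product: 3 (R)-4-bromobutan-2-ol
Conditions: LiBr, acetone, reflux
Reagents that add atoms: lithium bromide, [Li+].[Br-]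
Why: SN2 displacement of the primary tosylate by bromide at a carbon remote from the stereocentre.

Step 3
Reactants: 3 (R)-4-bromobutan-2-ol
Product: 4 (R)-(4-bromobutan-2-yloxy)(tert-butyl)dimethylsilane
Conditions: TBSCl, imidazole, DMF, rt
Reagents that add atoms: tert-butyldimethylsilyl chloride, CC(C)(C)[Si](C)(C)Cl
Why: Imidazole-promoted O-silylation gives the robust TBS ether that protects C3′–OH to the last step.

Step 4
Reactants: 3 (R)-4-bromobutan-2-ol
Product: 5 (R)-(4-bromobutan-2-yloxy)triethylsilane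
Conditions: TESCl, imidazole, CH2Cl2, 0 °C
Reagents that add atoms: triethylsilyl chloride, CC[Si](Cl)(CC)CC
Why: O-Silylation gives a TES ether (future C1–O) that can later be removed in the presence of the TBS ether.

Step 5
Reactants: 6 furan, 4 (R)-(4-bromobutan-2-yloxy)(tert-butyl)dimethylsilane
Product: 8 (R)-tert-butyl[4-(furan-2-yl)butan-2-yloxy]dimethylsilane, via 2-furyllithium 7 (not isolated)
Conditions: n-BuLi, THF, 0 °C; then 4, DMPU, 0 °C to rt
Reagents that add atoms: n-butyllithium, [Li]CCCC (its lithium stays only in 7)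
Why: α-Lithiation of furan followed by SN2 alkylation of the aryllithium with the primary bromide, not touching the stereocentre.

Step 6
Reactants: 8 (R)-tert-butyl[4-(furan-2-yl)butan-2-yloxy]dimethylsilane
Product: 9 (R)-[4-(5-bromofuran-2-yl)butan-2-yloxy](tert-butyl)dimethylsilane
Conditions: NBS, DMF, 0 °C, dark; used at once
Reagents that add atoms: N-bromosuccinimide, BrN1C(=O)CCC1=O
Why: Electrophilic aromatic bromination occurs at the only free α-position of the 2-alkylfuran.

Step 7
Reactants: 10 tert-butyl bromoacetate, 9 (R)-[4-(5-bromofuran-2-yl)butan-2-yloxy](tert-butyl)dimethylsilane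
Product: 12 tert-butyl 2-{5-[(3R)-3-(tert-butyldimethylsilyloxy)butyl]furan-2-yl}acetate, via Reformatsky zinc reagent 11 (not isolated)
Conditions: Zn dust, Me3SiCl (cat.), THF, rt; then 9, Pd(dba)2 (2 mol %), P(t-Bu)3 (2 mol %), THF, rt
Reagents that add atoms: zinc, [Zn] (stays only in 11)
Why: Palladium-catalysed α-arylation of the zinc ester enolate (Negishi-type coupling of a Reformatsky reagent) with the heteroaryl bromide gives the arylacetate under nearly neutral conditions.

Step 8
Reactants: 13 tert-butyl acetate, 14 acrolein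
Product: 16 racemic tert-butyl 3-hydroxypent-4-enoate, via tert-butyl acetate lithium enolate 15 (not isolated)
Conditions: LiN(iPr)2, THF, −78 °C; then 14, −78 °C; AcOH quench
Reagents that add atoms: lithium diisopropylamide, [Li]N(C(C)C)C(C)C (its lithium stays only in 15)
Why: Intermolecular acetate aldol addition (1,2-addition to the enal at −78 °C) builds C6–C9 with the C7 carbinol as a racemate that is resolved in step 9.

Step 9
Reactants: 16 racemic tert-butyl 3-hydroxypent-4-enoate
Product: 17 tert-butyl (3S)-3-hydroxypent-4-enoate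
Conditions: Ti(OiPr)4 (20 mol %), D-(−)-diisopropyl tartrate (24 mol %), t-BuOOH (0.6 equiv), 4 Å molecular sieves, CH2Cl2, −20 °C, to ca. 55–60 % conversion
Reagents that add atoms: none
Why: Sharpless kinetic resolution, in which the D-(−)-tartrate catalyst epoxidises the (R)-allylic alcohol much faster, so the (S)-alcohol (future C7) is recovered in high ee.

Step 10
Reactants: 17 tert-butyl (3S)-3-hydroxypent-4-enoate, 18 acryloyl chloride
Product: 19 tert-butyl (3S)-3-(acryloyloxy)pent-4-enoate
Conditions: iPr2NEt, CH2Cl2, −78 to 0 °C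
Reagents that add atoms: none
Why: O-Acylation of the secondary alcohol proceeds with retention because the C–O bond is not broken.

Step 11
Reactants: 19 tert-butyl (3S)-3-(acryloyloxy)pent-4-enoate
Product: 20 tert-butyl 2-[(2S)-5-oxo-2,5-dihydrofuran-2-yl]acetate
Conditions: (H2IMes)(PCy3)Cl2Ru=CHPh (second-generation Grubbs catalyst, 5 mol %), CH2Cl2 (0.01 M), reflux
Reagents that add atoms: none
Why: Ring-closing metathesis of the vinyl and acrylate groups forms the five-membered butenolide with loss of ethene and without involving the stereocentre.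

Step 12
Reactants: 12 tert-butyl 2-{5-[(3R)-3-(tert-butyldimethylsilyloxy)butyl]furan-2-yl}acetate, 20 tert-butyl 2-[(2S)-5-oxo-2,5-dihydrofuran-2-yl]acetate
Product: 22 Michael adduct lactone diester (6S,7S; both C11 epimers), via furylacetate lithium enolate 21 (not isolated)
Conditions: LiN(iPr)2, THF, −78 °C; then 20, −78 °C, 1 h; AcOH, −78 °C
Reagents that add atoms: lithium diisopropylamide, [Li]N(C(C)C)C(C)C (its lithium stays only in 21)
Why: Intermolecular Michael addition joins the two fragments at C6–C11, the ester enolate attacking the butenolide face anti to the C7 CH2CO2tBu group so that 6S is set trans to it from 7S, while C11 forms unselectively and is fixed in step 20.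

Step 13
Reactants: 22 Michael adduct lactone diester
Product: 23 C7-hydroxy C4-Weinreb amide di-tert-butyl ester
Conditions: MeNHOMe·HCl, AlMe3, CH2Cl2, 0 °C to rt; aq. KNaC4H4O6 work-up; used crude
Reagents that add atoms: N,O-dimethylhydroxylamine hydrochloride, CNOC.Cl
Why: Weinreb aminolysis with the aluminium amide opens only the γ-lactone (hindered tert-butyl esters are inert), freeing C7–OH with retention and turning C4 into a Weinreb amide.

Step 14
Reactants: 23 C7-hydroxy C4-Weinreb amide di-tert-butyl ester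
Product: 24 C7-O-triethylsilyl Weinreb amide
Conditions: TESCl, imidazole, DMF, 0 °C
Reagents that add atoms: triethylsilyl chloride, CC[Si](Cl)(CC)CC
Why: O-Silylation blocks C7–OH so that it can neither relactonise onto C4 nor quench the Grignard reagent.

Step 15
Reactants: 5 (R)-(4-bromobutan-2-yloxy)triethylsilane, 24 C7-O-triethylsilyl Weinreb amide
Product: 26 C4 ketone with C1 and C7 TES ethers, via alkylmagnesium bromide 25 (not isolated)
Conditions: Mg, THF, rt; then 24, THF, −20 to 0 °C (2.5 equiv of 25); aq. NH4Cl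
Reagents that add atoms: magnesium, [Mg] (stays only in 25)
Why: Weinreb ketone synthesis, in which the Grignard reagent adds once and the magnesium chelate collapses to the C4 ketone only on work-up, leaving tert-butyl esters and silyl ethers intact and bringing in C1 already (R).

Step 16
Reactants: 26 C4 ketone with C1 and C7 TES ethers
Product: 27 C4 1,3-dioxolane
Conditions: (Me3SiOCH2)2, Me3SiOTf (10 mol %), CH2Cl2, −78 to −20 °C; pyridine quench
Reagents that add atoms: 1,2-bis(trimethylsilyloxy)ethane, C[Si](C)(C)OCCO[Si](C)(C)C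
Why: Noyori ketalisation under aprotic low-temperature conditions masks the C4 ketone (which would otherwise form a hemiketal with C1–OH and enolise in step 20) without harming silyl ethers, esters or the furan.

Step 17
Reactants: 27 C4 1,3-dioxolane
Product: 28 C9,C10 diacid
Conditions: Me3SiOTf (5 equiv), 2,6-lutidine (7 equiv), CH2Cl2, 0 °C to rt; aq. citric acid work-up
Reagents that add atoms: none
Why: Silyl triflate-mediated cleavage of both tert-butyl esters (loss of 2-methylpropene from the O-silylated esters, silyl esters hydrolysed on work-up) under lutidine buffering spares the ketone ketal, the silyl ethers and the acid-sensitive furan.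

Step 18
Reactants: 28 C9,C10 diacid
Product: 30 ring B lactone seco acid, via dihydroxy diacid 29 (not isolated)
Conditions: HF·pyridine, pyridine, THF, 0 °C to rt; then toluene, 40 °C
Reagents that add atoms: none
Why: Fluoride desilylation removes the two TES ethers faster than the TBS ether, and the freed C7–OH closes ring B by γ-lactonisation onto the C10 acid (the C9 acid could only give a β-lactone), placing C5 and C8 cis as fixed in step 12.

Step 19
Reactants: 30 ring B lactone seco acid
Product: 31 ring A/ring B bislactone (C4 dioxolane; C3′ TBS ether; both C11 epimers)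
Conditions: 2-methyl-6-nitrobenzoic anhydride (1.5 equiv), DMAP (6 equiv), CH2Cl2 (1 mM), rt, 30 added over 12 h
Reagents that add atoms: none
Why: Shiina macrolactonisation, in which the mixed anhydride of the C9 acid is captured by C1–OH under high dilution, closes the ten-membered ring with retention at C1.

Step 20
Reactants: 31 ring A/ring B bislactone
Product: 33 protected cordycicadin B (1R,6S,7S,11S), via lactone lithium enolate 32 (not isolated)
Conditions: LiN(SiMe3)2 (1.3 equiv), THF, −78 °C, 30 min; then AcOH in THF, −78 °C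
Reagents that add atoms: lithium bis(trimethylsilyl)amide, [Li]N([Si](C)(C)C)[Si](C)(C)C (its lithium stays only in 32)
Why: Kinetic protonation of the lactone enolate, in which only the doubly activated C11–H is removed and the planar enolate is protonated on the face opposite the C5 and C8 bonds, puts the furyl group cis to them (11S) from either C11 epimer.

Step 21
Reactants: 33 protected cordycicadin B
Product: 34 cordycicadin B
Conditions: HF (48 % aq.), MeCN, 0 °C to rt
Reagents that add atoms: water, O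
Why: Acid-mediated global deprotection (Si–O cleavage of the TBS ether and hydrolysis of the dioxolane) runs under non-enolising conditions, so the C11 configuration is kept.

## Compound list

1 | (R)-butane-1,3-diol | C[C@@H](O)CCO | starting material
2 | (R)-3-hydroxybutyl 4-methylbenzenesulfonate | C[C@@H](O)CCOS(=O)(=O)c1ccc(C)cc1 | intermediate
3 | (R)-4-bromobutan-2-ol | C[C@@H](O)CCBr | intermediate
4 | (R)-(4-bromobutan-2-yloxy)(tert-butyl)dimethylsilane | C[C@@H](O[Si](C)(C)C(C)(C)C)CCBr | intermediate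
5 | (R)-(4-bromobutan-2-yloxy)triethylsilane | C[C@@H](O[Si](CC)(CC)CC)CCBr | intermediate
6 | furan | c1ccoc1 | starting material
7 | 2-furyllithium (not isolated) | [Li]c1ccco1 | intermediate
8 | (R)-tert-butyl[4-(furan-2-yl)butan-2-yloxy]dimethylsilane | C[C@@H](O[Si](C)(C)C(C)(C)C)CCc1ccco1 | intermediate
9 | (R)-[4-(5-bromofuran-2-yl)butan-2-yloxy](tert-butyl)dimethylsilane | C[C@@H](O[Si](C)(C)C(C)(C)C)CCc1ccc(Br)o1 | intermediate
10 | tert-butyl bromoacetate | BrCC(=O)OC(C)(C)C | starting material
11 | (2-tert-butoxy-2-oxoethyl)zinc bromide (not isolated) | Br[Zn]CC(=O)OC(C)(C)C | intermediate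
12 | tert-butyl 2-{5-[(3R)-3-(tert-butyldimethylsilyloxy)butyl]furan-2-yl}acetate | C[C@@H](O[Si](C)(C)C(C)(C)C)CCc1ccc(CC(=O)OC(C)(C)C)o1 | intermediate
13 | tert-butyl acetate | CC(=O)OC(C)(C)C | starting material
14 | acrolein (prop-2-enal) | C=CC=O | starting material
15 | lithium 1-tert-butoxyethenolate (not isolated) | C=C(O[Li])OC(C)(C)C | intermediate
16 | racemic tert-butyl 3-hydroxypent-4-enoate | C=CC(O)CC(=O)OC(C)(C)C | intermediate
17 | tert-butyl (3S)-3-hydroxypent-4-enoate | C=C[C@@H](O)CC(=O)OC(C)(C)C | intermediate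
18 | acryloyl chloride | C=CC(Cl)=O | starting material
19 | tert-butyl (3S)-3-(acryloyloxy)pent-4-enoate | C=C[C@@H](OC(=O)C=C)CC(=O)OC(C)(C)C | intermediate
20 | tert-butyl 2-[(2S)-5-oxo-2,5-dihydrofuran-2-yl]acetate | O=C1C=C[C@H](CC(=O)OC(C)(C)C)O1 | intermediate
21 | lithium enolate of 12 (not isolated) | C[C@@H](O[Si](C)(C)C(C)(C)C)CCc1ccc(C=C(O[Li])OC(C)(C)C)o1 | intermediate
22 | tert-butyl 2-{5-[(3R)-3-(tert-butyldimethylsilyloxy)butyl]furan-2-yl}-2-[(2S,3S)-2-(2-tert-butoxy-2-oxoethyl)-5-oxooxolan-3-yl]acetate, both C11 epimers | O=C1C[C@@H](C(c2ccc(CC[C@@H](C)O[Si](C)(C)C(C)(C)C)o2)C(=O)OC(C)(C)C)[C@H](CC(=O)OC(C)(C)C)O1 | intermediate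
23 | di-tert-butyl (3S,4S)-2-{5-[(3R)-3-(tert-butyldimethylsilyloxy)butyl]furan-2-yl}-4-hydroxy-3-{2-[methoxy(methyl)amino]-2-oxoethyl}hexanedioate, both C2 (= C11) epimers | CON(C)C(=O)C[C@@H](C(c1ccc(CC[C@@H](C)O[Si](C)(C)C(C)(C)C)o1)C(=O)OC(C)(C)C)[C@@H](O)CC(=O)OC(C)(C)C | intermediate
24 | 4-O-triethylsilyl ether of 23 | CON(C)C(=O)C[C@@H](C(c1ccc(CC[C@@H](C)O[Si](C)(C)C(C)(C)C)o1)C(=O)OC(C)(C)C)[C@@H](O[Si](CC)(CC)CC)CC(=O)OC(C)(C)C | intermediate
25 | (R)-[3-(triethylsilyloxy)butyl]magnesium bromide (not isolated) | C[C@@H](O[Si](CC)(CC)CC)CC[Mg]Br | intermediate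
26 | di-tert-butyl (3S,4S)-2-{5-[(3R)-3-(tert-butyldimethylsilyloxy)butyl]furan-2-yl}-3-[(5R)-2-oxo-5-(triethylsilyloxy)hexyl]-4-(triethylsilyloxy)hexanedioate, both C11 epimers | C[C@@H](O[Si](CC)(CC)CC)CCC(=O)C[C@@H](C(c1ccc(CC[C@@H](C)O[Si](C)(C)C(C)(C)C)o1)C(=O)OC(C)(C)C)[C@@H](O[Si](CC)(CC)CC)CC(=O)OC(C)(C)C | intermediate
27 | di-tert-butyl (3S,4S)-2-{5-[(3R)-3-(tert-butyldimethylsilyloxy)butyl]furan-2-yl}-4-(triethylsilyloxy)-3-({2-[(3R)-3-(triethylsilyloxy)butyl]-1,3-dioxolan-2-yl}methyl)hexanedioate, both C11 epimers | C[C@@H](O[Si](CC)(CC)CC)CCC1(OCCO1)C[C@@H](C(c2ccc(CC[C@@H](C)O[Si](C)(C)C(C)(C)C)o2)C(=O)OC(C)(C)C)[C@@H](O[Si](CC)(CC)CC)CC(=O)OC(C)(C)C | intermediate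
28 | hexanedioic acid corresponding to 27 (both tert-butyl esters cleaved), both C11 epimers | C[C@@H](O[Si](CC)(CC)CC)CCC1(OCCO1)C[C@@H](C(c2ccc(CC[C@@H](C)O[Si](C)(C)C(C)(C)C)o2)C(O)=O)[C@@H](O[Si](CC)(CC)CC)CC(O)=O | intermediate
29 | (3S,4S)-2-{5-[(3R)-3-(tert-butyldimethylsilyloxy)butyl]furan-2-yl}-4-hydroxy-3-({2-[(3R)-3-hydroxybutyl]-1,3-dioxolan-2-yl}methyl)hexanedioic acid (not isolated), both C11 epimers | C[C@@H](O)CCC1(OCCO1)C[C@@H](C(c2ccc(CC[C@@H](C)O[Si](C)(C)C(C)(C)C)o2)C(O)=O)[C@@H](O)CC(O)=O | intermediate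
30 | 2-[(2S,3S)-4-{5-[(3R)-3-(tert-butyldimethylsilyloxy)butyl]furan-2-yl}-3-({2-[(3R)-3-hydroxybutyl]-1,3-dioxolan-2-yl}methyl)-5-oxooxolan-2-yl]acetic acid, both C4 (= C11) epimers | C[C@@H](O)CCC1(OCCO1)C[C@@H]2[C@H](CC(O)=O)OC(=O)C2c3ccc(CC[C@@H](C)O[Si](C)(C)C(C)(C)C)o3 | intermediate
31 | C4 ethylene ketal and C3′ TBS ether of cordycicadin B and of its C11 epimer (1R,6S,7S,3′R) | C[C@@H]1CCC2(OCCO2)C[C@@H]3[C@H](CC(=O)O1)OC(=O)C3c4ccc(CC[C@@H](C)O[Si](C)(C)C(C)(C)C)o4 | intermediate
32 | lithium enolate of 31 (C10–OLi, C10=C11; not isolated) | C[C@@H]1CCC2(OCCO2)C[C@@H]3[C@H](CC(=O)O1)OC(O[Li])=C3c4ccc(CC[C@@H](C)O[Si](C)(C)C(C)(C)C)o4 | intermediate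
33 | C4 ethylene ketal and C3′ TBS ether of cordycicadin B (1R,6S,7S,11S,3′R; furyl, C5 and C8 all cis on ring B) | C[C@@H]1CCC2(OCCO2)C[C@@H]3[C@H](CC(=O)O1)OC(=O)[C@@H]3c4ccc(CC[C@@H](C)O[Si](C)(C)C(C)(C)C)o4 | intermediate
34 | cordycicadin B | C[C@@H]1CCC(=O)C[C@@H]2[C@H](CC(=O)O1)OC(=O)[C@@H]2c1ccc(CC[C@@H](C)O)o1 | target

## Step count

Total steps: 21.
Longest linear sequence: 16 steps (1, 2, 3, 5, 6, 7, 12, 13, 14, 15, 16, 17, 18, 19, 20, 21).

## Steps most likely to fail and fallbacks

Step 12 (Michael addition). The risk is proton transfer from the butenolide γ-position to the basic enolate, which lowers the yield and can racemise 20. The fallback sets out from 12 (with 20) and returns at 22. Compound 12 is converted with LiN(iPr)2 and Me3SiCl (THF, −78 °C) into the O-trimethylsilyl ketene acetal F1. F1 is added to 20 in a Mukaiyama–Michael reaction under Me3SiOTf catalysis (10 mol %, CH2Cl2, −78 °C), where no basic enolate is present and attack is again anti to the C7 substituent. The resulting 2-silyloxy-4,5-dihydrofuran adduct F2 is hydrolysed on aqueous work-up to 22.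

Step 19 (ten-membered ring closure). The risk is dimer or oligomer formation instead of ring A. The fallback sets out from 24 and returns at 31, closing ring A by olefin metathesis at C2=C3 instead of at the ester bond.
- Amide 24 reacts with CH2=CHMgBr (THF, −20 °C, acidic quench) to give the vinyl ketone F3.
- Me3SiOTf/2,6-lutidine followed by HF·pyridine removes the tert-butyl and TES groups and closes ring B, giving the enone lactone acid F4.
- Esterification with (R)-but-3-en-2-ol (C[C@@H](O)C=C; EDC·HCl, cat. DMAP, CH2Cl2, 0 °C) gives the but-3-en-2-yl ester F5.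
- Ring-closing metathesis with (H2IMes)(PCy3)Cl2Ru=CHPh (second-generation Grubbs catalyst, CH2Cl2, 1 mM, reflux) gives the ten-membered enone lactone F6.
- Conjugate reduction with [(Ph3P)CuH]6 (toluene, rt) gives the ring A ketone F7.
- Ketalisation as in step 16 gives 31.

Step 20 (kinetic protonation). The risk is poor facial selectivity or partial return to the trans lactone. The fallback sets out from 31 and returns at 33. The enolate 32 is trapped with PhSeBr (THF, −78 °C) to give the α-phenylselanyl lactone F8. Radical reduction with Bu3SnH and Et3B/air (toluene, −78 °C) then delivers the hydrogen atom to the planar C11 radical from the face opposite C5 and C8, giving 33 by a non-ionic pathway.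

## Further compounds

F1 | step 12 | O-trimethylsilyl ketene acetal of 12: tert-butyl{(2R)-4-[5-(2-tert-butoxy-2-trimethylsilyloxyethenyl)furan-2-yl]butan-2-yloxy}dimethylsilane | C[C@@H](O[Si](C)(C)C(C)(C)C)CCc1ccc(C=C(O[Si](C)(C)C)OC(C)(C)C)o1
F2 | step 12 | 2-trimethylsilyloxy-4,5-dihydrofuran form of adduct 22 (4S,5S on the dihydrofuran), both C11 epimers | C[Si](C)(C)OC1=C[C@@H](C(c2ccc(CC[C@@H](C)O[Si](C)(C)C(C)(C)C)o2)C(=O)OC(C)(C)C)[C@H](CC(=O)OC(C)(C)C)O1
F3 | step 19 | vinyl ketone: di-tert-butyl (3S,4S)-2-{5-[(3R)-3-(tert-butyldimethylsilyloxy)butyl]furan-2-yl}-3-(2-oxobut-3-enyl)-4-(triethylsilyloxy)hexanedioate, both C11 epimers | C=CC(=O)C[C@@H](C(c1ccc(CC[C@@H](C)O[Si](C)(C)C(C)(C)C)o1)C(=O)OC(C)(C)C)[C@@H](O[Si](CC)(CC)CC)CC(=O)OC(C)(C)C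
F4 | step 19 | enone lactone acid: 2-[(2S,3S)-4-{5-[(3R)-3-(tert-butyldimethylsilyloxy)butyl]furan-2-yl}-5-oxo-3-(2-oxobut-3-enyl)oxolan-2-yl]acetic acid, both C11 epimers | C=CC(=O)C[C@@H]1[C@H](CC(O)=O)OC(=O)C1c2ccc(CC[C@@H](C)O[Si](C)(C)C(C)(C)C)o2
F5 | step 19 | (2R)-but-3-en-2-yl ester of F4 | C=CC(=O)C[C@@H]1[C@H](CC(=O)O[C@H](C)C=C)OC(=O)C1c2ccc(CC[C@@H](C)O[Si](C)(C)C(C)(C)C)o2
F6 | step 19 | ten-membered enone lactone: 2,3-didehydro C3′ TBS ether of cordycicadin B and its C11 epimer (E/Z mixture) | C[C@@H]1C=CC(=O)C[C@@H]2[C@H](CC(=O)O1)OC(=O)C2c3ccc(CC[C@@H](C)O[Si](C)(C)C(C)(C)C)o3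
F7 | step 19 | ring A ketone: C3′ TBS ether of cordycicadin B and of its C11 epimer | C[C@@H]1CCC(=O)C[C@@H]2[C@H](CC(=O)O1)OC(=O)C2c3ccc(CC[C@@H](C)O[Si](C)(C)C(C)(C)C)o3
F8 | step 20 | α-phenylselanyl lactone: 11-phenylselanyl derivative of 31 | C[C@@H]1CCC2(OCCO2)C[C@@H]3[C@H](CC(=O)O1)OC(=O)C3([Se]c4ccccc4)c5ccc(CC[C@@H](C)O[Si](C)(C)C(C)(C)C)o5
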